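(The runs stem from a simulated flask for an exercise; noise was put on by code.)

The vessel was closed, stirred and held at one temperature; in it X went first to G, and G with J went on to D, with E as the catalyst.

the same everywhere: X 33 mM

| flask | J | E | remark |
|---|---|---|---|
| maple | 39.6 mM | 1.4 mM | run made earlier |
| oak | 39.6 mM | 2 mM | run made earlier |
| elm | 20 mM | 2.7 mM | run made earlier |
| flask | 39.6 mM | 2.7 mM |  |

| run | time / min | D / % | X / % |
|---|---|---|---|
| maple | 2.50 | 1 | 82 |
| maple | 5.00 | 2 | 67 |
| maple | 6.00 | 3 | 65 |
| maple | 10.0 | 9 | 51 |
| maple | 12.0 | 15 | 48 |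
| maple | 15.0 | 20 | 43 |
| oak | 2.50 | 1 | 80 |
| oak | 5.00 | 6 | 66 |
| oak | 6.00 | 8 | 61 |
| oak | 10.0 | 15 | 49 |
| oak | 12.0 | 22 | 46 |
| oak | 15.0 | 27 | 37 |
| elm | 1.33 | 1 | 86 |
| elm | 4.00 | 4 | 66 |
| elm | 8.00 | 12 | 50 |
| elm | 12.0 | 23 | 37 |
| elm | 15.0 | 26 | 34 |

(each reading ± 1.5 percentage points)

- apparent order in J when 20% of the X are converted (percent change of the rate of making D for one percent more J charged)
- apparent order in E when 20% of the X are converted (percent change of the rate of making D for one percent more E charged)

- steps thought possible: X + E <-> E + G; 2 E <-> Q; J + L -> E + D; E + G <-> L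

You asked for a quick number, and your forecast was 0.15 in J and 0.52 in E, on the ground that “Capture of L by J is fast, and formation of L limits the rate.” I reckoned for myself and replaced each curve of D by its mean slope. The first loss of X, which I took to be a step without J, had a constant of 0.0794 min⁻¹ in maple and 0.113 min⁻¹ in elm, so its order in E was 0.543. Oak made D at a mean 0.0210 min⁻¹ as a fraction of the X charged, which that order scales to 0.0247 min⁻¹ at the flask's E. Elm, with the flask's E, made 0.0200 min⁻¹. As fractions of the flask's charge of J, the mean J stood at 0.863 in oak and 0.380 in elm. That gave 0.258, my figure and higher than the forecast's: the mean-window order in J, the logarithm of the ratio of mean rates at equal E over the logarithm of the ratio of mean J. Oak's last J, 0.775, lay off the mean by enough to move the rate 2.73%, so the mean served, but with a scatter of 1.5 percentage points on each reading my figure stayed rough.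

The flask gave 0.29 in J and 0.54 in E, so the forecast held for E, while for J it came to about half the flask's value, and my mean-window order of 0.258 stood nearer.

    X + E ⇌ E + G (K = 1.60, k = 120 M⁻¹ min⁻¹)
    2 E ⇌ Q, settled at all times (K = 700 M⁻¹)
    J + L → E + D (k = 71.0 M⁻¹ min⁻¹)
    E + G ⇌ L (K = 220 M⁻¹, k = 97.0 M⁻¹ min⁻¹)

Part of the reason for so low an order lies in Q, an off-cycle form, which held 55.4% of the catalyst at 2.00 min. In the run of this flask without the joining of two E to Q, the order in J rose from 0.29 to 0.51, and the rate at 20% conversion stood at 1.87 times the actual one.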